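The benzene ring is grown onto the furan, not coupled to it. The hydroquinone is a benzene ring (C1′–C6′) with oxygen on C1′ and C4′, furan C5 attached at C2′ and hydrogen on C3′, C5′ and C6′, which is the substitution pattern a chromium-templated [3+2+1] benzannulation delivers. In one operation an alkenyl(methoxy)carbene (C4′, C5′, C6′), one carbonyl ligand (C1′) and the ethynyl group of a 2-ethynylfuran (C2′, C3′) are joined through three C–C bonds, and the two oxygens emerge differentiated as OH and OMe. The alkyne precursor is the complete side-chain ester, both stereocentres set, with a bare ethynyl group on furan C5.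

Key step: step 9

Remark: by CIP analysis both stereocentres are R (carbinol: O > furan C3 > CH2 > H); the vinylcarbene partner is used as its (E)-β-trimethylsilyl derivative, because the unsubstituted vinyl complex polymerises readily, and the silyl group is a traceless spectator that leaves the ring skeleton and the three new bonds unchanged.

Step 1
Reactants: 1 4-methylpent-3-enoic acid
Product: 2 N-methoxy-N,4-dimethylpent-3-enamide
Conditions: CDI, CH2Cl2, rt; MeNH(OMe)·HCl, rt; aq. NaHCO3 wash
Reagents that add atoms: N,O-dimethylhydroxylamine hydrochloride, CNOC.Cl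
Why: Acyl imidazole formation and aminolysis (Weinreb amide synthesis) proceed under near-neutral conditions that should not move the β,γ-double bond into conjugation.

Step 2
Reactants: 3 4-bromofuran-2-carbaldehyde
Product: 4 2-(4-bromofuran-2-yl)-1,3-dioxolane
Conditions: HOCH2CH2OH, p-TsOH (cat.), benzene, reflux, Dean–Stark
Reagents that add atoms: ethylene glycol, OCCO
Why: Acid-catalysed acetalisation with azeotropic removal of water masks the aldehyde against the organolithium chemistry of step 3.

Step 3
Reactants: 4 2-(4-bromofuran-2-yl)-1,3-dioxolane; 2 N-methoxy-N,4-dimethylpent-3-enamide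
Product: 6 1-[5-(1,3-dioxolan-2-yl)furan-3-yl]-4-methylpent-3-en-1-one, via furyllithium 5 (not isolated)
Conditions: n-BuLi, Et2O, −78 °C; 2, −78 °C; AcOH, −78 °C
Reagents that add atoms: none
Why: Bromine–lithium exchange at −78 °C in ether should outrun migration of lithium to the furan α-position, the Weinreb ketone synthesis stops at the chelated tetrahedral adduct, and the cold acetic acid quench should keep the β,γ-enone out of conjugation.

Step 4
Reactants: 6 1-[5-(1,3-dioxolan-2-yl)furan-3-yl]-4-methylpent-3-en-1-one
Product: 7 (1R)-1-[5-(1,3-dioxolan-2-yl)furan-3-yl]-4-methylpent-3-en-1-ol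
Conditions: (S)-2-methyl-CBS-oxazaborolidine (0.2 equiv), catecholborane, toluene, −78 °C; MeOH, then aq. NaOH wash
Reagents that add atoms: none
Why: In the Corey–Bakshi–Shibata reduction the ketone binds the catalyst boron anti to the larger 3-furyl group and hydride is delivered to the Si face, which should set the R carbinol as the (S)-catalyst does for aryl alkyl ketones, while catecholborane leaves the trisubstituted alkene alone.

Step 5
Reactants: 7 (1R)-1-[5-(1,3-dioxolan-2-yl)furan-3-yl]-4-methylpent-3-en-1-ol
Product: 8 4-[(1R)-1-hydroxy-4-methylpent-3-en-1-yl]furan-2-carbaldehyde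
Conditions: PPTS (cat.), acetone/H2O, rt
Reagents that add atoms: water, O
Why: Acetal hydrolysis of a 2-furyl dioxolane proceeds under acid too mild to ionise the 3-furyl carbinol or to hydrate the alkene.

Step 6
Reactants: 8 4-[(1R)-1-hydroxy-4-methylpent-3-en-1-yl]furan-2-carbaldehyde
Product: 9 (1R)-1-(5-ethynylfuran-3-yl)-4-methylpent-3-en-1-ol
Conditions: dimethyl (1-diazo-2-oxopropyl)phosphonate, K2CO3, MeOH, 0 °C to rt
Reagents that add atoms: dimethyl (1-diazo-2-oxopropyl)phosphonate, CC(=O)C(=[N+]=[N-])P(=O)(OC)OC
Why: Seyferth–Gilbert homologation in its Ohira–Bestmann form converts the aldehyde into the terminal alkyne through an alkylidene carbene, tolerates the free alcohol, and is placed before esterification so that no ester meets methanolic carbonate.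

Step 7
Reactants: 9 (1R)-1-(5-ethynylfuran-3-yl)-4-methylpent-3-en-1-ol; 10 (R)-2-methylbutanoic acid
Product: 11 (1R)-1-(5-ethynylfuran-3-yl)-4-methylpent-3-en-1-yl (2R)-2-methylbutanoate
Conditions: DCC, DMAP (0.1 equiv), CH2Cl2, 0 °C
Reagents that add atoms: none
Why: Steglich esterification acylates the alcohol oxygen without touching the C–O bond, so the carbinol configuration is retained, and the purely alkyl-substituted α-centre of the acid should not epimerise at 0 °C with catalytic DMAP.

Step 8
Reactants: 12 (E)-(2-bromoethenyl)trimethylsilane; 13 chromium hexacarbonyl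
Product: 16 pentacarbonyl{methoxy[(E)-2-(trimethylsilyl)ethenyl]carbene}chromium(0), via silylvinyllithium 14 (not isolated), via lithium acylchromate 15 (not isolated)
Conditions: t-BuLi (2 equiv), Et2O, −78 °C; Cr(CO)6, −78 °C to rt; MeOTf, CH2Cl2, 0 °C
Reagents that add atoms: methyl trifluoromethanesulfonate, COS(=O)(=O)C(F)(F)F
Why: In this Fischer carbene synthesis the vinyllithium, formed with retention of E geometry, adds to a carbonyl ligand and the acyl chromate is O-methylated by a hard electrophile, the β-silyl group blocking the conjugate-addition polymerisation of the parent vinyl complex.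

Step 9
Reactants: 11 (1R)-1-(5-ethynylfuran-3-yl)-4-methylpent-3-en-1-yl (2R)-2-methylbutanoate; 16 pentacarbonyl{methoxy[(E)-2-(trimethylsilyl)ethenyl]carbene}chromium(0)
Product: 18 (1R)-1-[5-(2-hydroxy-5-methoxyphenyl)furan-3-yl]-4-methylpent-3-en-1-yl (2R)-2-methylbutanoate, via aryl trimethylsilyl ether 17 (not isolated)
Conditions: 16 (1.5 equiv), THF (0.05 M), 50 °C, Ar; then air, rt; 5% aq. citric acid, THF, rt
Reagents that add atoms: none
Why: Loss of one CO from 16 lets alkyne 11 coordinate and insert into the Cr=C bond with its terminal carbon bonding to the carbene carbon, CO insertion then gives a chromium-bound dienylketene in which the furyl-bearing carbon is joined to the new carbonyl carbon, and ring closure followed by a 1,3 shift of silicon from carbon to oxygen aromatises the cyclohexadienone to silyl ether 17, which dilute acid cleaves to phenol 18. The closest known reaction type is the Dötz benzannulation of alkenyl(alkoxy)carbene chromium complexes with terminal aryl alkynes, for which β-silylvinyl complexes serve as stable stand-ins for the parent vinyl complex. The benzene ring closes by 6π electrocyclisation of the metal-bound dienylketene, which bonds the ketene carbon to the silyl-bearing vinyl carbon. No stereocentre is formed, and the two existing ones are remote from the alkyne and should be untouched at 50 °C under neutral conditions. The step needs regioselective insertion, which the terminal alkyne secures because the bulky furyl end stays away from the carbene carbon and so ends ortho to the new oxygen and meta to OMe, and it needs phenol formation to beat cyclopentannulation, which alkenyl complexes in THF favour.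

Step 10
Reactants: 18 (1R)-1-[5-(2-hydroxy-5-methoxyphenyl)furan-3-yl]-4-methylpent-3-en-1-yl (2R)-2-methylbutanoate
Product: 20 (1R)-1-[5-(2,5-dihydroxyphenyl)furan-3-yl]-4-methylpent-3-en-1-yl (2R)-2-methylbutanoate, via furylbenzoquinone 19 (not isolated)
Conditions: PhI(OAc)2, MeCN/H2O, 0 °C; then aq. Na2S2O4, EtOAc, rt, Ar
Reagents that add atoms: water, O
Why: Phenol-directed iodine(III) oxidation forms an aryloxyiodane that water attacks at the methoxy-bearing para carbon, the hemiketal loses methanol to give the quinone (oxidative demethylation of a 4-methoxyphenol), and dithionite then reduces the quinone to the hydroquinone without affecting the ester, alkene or furan.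

Compound list
1 | 4-methylpent-3-enoic acid | CC(C)=CCC(=O)O | starting material
2 | N-methoxy-N,4-dimethylpent-3-enamide | CC(C)=CCC(=O)N(C)OC | intermediate
3 | 4-bromofuran-2-carbaldehyde | O=Cc1cc(Br)co1 | starting material
4 | 2-(4-bromofuran-2-yl)-1,3-dioxolane | Brc1coc(C2OCCO2)c1 | intermediate
5 | [5-(1,3-dioxolan-2-yl)furan-3-yl]lithium (furyllithium, not isolated) | [Li]c1coc(C2OCCO2)c1 | intermediate
6 | 1-[5-(1,3-dioxolan-2-yl)furan-3-yl]-4-methylpent-3-en-1-one | CC(C)=CCC(=O)c1coc(C2OCCO2)c1 | intermediate
7 | (1R)-1-[5-(1,3-dioxolan-2-yl)furan-3-yl]-4-methylpent-3-en-1-ol | O[C@H](CC=C(C)C)c1coc(C2OCCO2)c1 | intermediate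
8 | 4-[(1R)-1-hydroxy-4-methylpent-3-en-1-yl]furan-2-carbaldehyde | O[C@H](CC=C(C)C)c1coc(C=O)c1 | intermediate
9 | (1R)-1-(5-ethynylfuran-3-yl)-4-methylpent-3-en-1-ol | O[C@H](CC=C(C)C)c1coc(C#C)c1 | intermediate
10 | (R)-2-methylbutanoic acid | CC[C@@H](C)C(=O)O | starting material
11 | (1R)-1-(5-ethynylfuran-3-yl)-4-methylpent-3-en-1-yl (2R)-2-methylbutanoate | CC[C@@H](C)C(=O)O[C@H](CC=C(C)C)c1coc(C#C)c1 | intermediate
12 | (E)-(2-bromoethenyl)trimethylsilane | C[Si](C)(C)/C=C/Br | starting material
13 | chromium hexacarbonyl | O=C=[Cr](=C=O)(=C=O)(=C=O)(=C=O)=C=O | starting material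
14 | [(E)-2-(trimethylsilyl)ethenyl]lithium (silylvinyllithium, not isolated) | [Li]/C=C/[Si](C)(C)C | intermediate
15 | lithium pentacarbonyl[(E)-3-(trimethylsilyl)prop-2-enoyl]chromate (lithium acylchromate, not isolated) | [Li+].[O-]C(/C=C/[Si](C)(C)C)=[Cr](=C=O)(=C=O)(=C=O)(=C=O)=C=O | intermediate
16 | pentacarbonyl{methoxy[(E)-2-(trimethylsilyl)ethenyl]carbene}chromium(0) | COC(/C=C/[Si](C)(C)C)=[Cr](=C=O)(=C=O)(=C=O)(=C=O)=C=O | intermediate
17 | (1R)-1-{5-[5-methoxy-2-(trimethylsilyloxy)phenyl]furan-3-yl}-4-methylpent-3-en-1-yl (2R)-2-methylbutanoate (aryl trimethylsilyl ether, not isolated) | CC[C@@H](C)C(=O)O[C@H](CC=C(C)C)c1coc(-c2cc(OC)ccc2O[Si](C)(C)C)c1 | intermediate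
18 | (1R)-1-[5-(2-hydroxy-5-methoxyphenyl)furan-3-yl]-4-methylpent-3-en-1-yl (2R)-2-methylbutanoate | CC[C@@H](C)C(=O)O[C@H](CC=C(C)C)c1coc(-c2cc(OC)ccc2O)c1 | intermediate
19 | (1R)-1-[5-(3,6-dioxocyclohexa-1,4-dien-1-yl)furan-3-yl]-4-methylpent-3-en-1-yl (2R)-2-methylbutanoate (furylbenzoquinone, not isolated) | CC[C@@H](C)C(=O)O[C@H](CC=C(C)C)c1coc(C2=CC(=O)C=CC2=O)c1 | intermediate
20 | (1R)-1-[5-(2,5-dihydroxyphenyl)furan-3-yl]-4-methylpent-3-en-1-yl (2R)-2-methylbutanoate (CNP0144658.1) | CC[C@@H](C)C(=O)O[C@H](CC=C(C)C)c1coc(-c2cc(O)ccc2O)c1 | target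

Total step count: 10 (steps 1–10).
Longest linear sequence: 8 steps (2, 3, 4, 5, 6, 7, 9, 10) from 4-bromofuran-2-carbaldehyde 3.

Steps most likely to fail

Step 9 (benzannulation). The chromium-bound vinylketene may divert to cyclobutenone or other non-phenolic products, the electron-rich ethynylfuran may oligomerise at the metal, or the shift of silicon from carbon to oxygen may be incomplete. The fallback uses a purchased arene instead of building it, and sets out from Weinreb amide 2. 2,4-Dibromofuran would be coupled at its more reactive C2–Br bond with (2,5-dimethoxyphenyl)boronic acid (Pd(PPh3)4, aq. Na2CO3, DME, 80 °C, Suzuki coupling) to give 4-bromo-2-(2,5-dimethoxyphenyl)furan F1. Bromine–lithium exchange (n-BuLi, Et2O, −78 °C) would give [5-(2,5-dimethoxyphenyl)furan-3-yl]lithium F2, which is acylated in the same flask with 2 to 1-[5-(2,5-dimethoxyphenyl)furan-3-yl]-4-methylpent-3-en-1-one F3. CBS reduction as in step 4 should give (1R)-1-[5-(2,5-dimethoxyphenyl)furan-3-yl]-4-methylpent-3-en-1-ol F4, and Steglich esterification with acid 10 the dimethyl ether (1R)-1-[5-(2,5-dimethoxyphenyl)furan-3-yl]-4-methylpent-3-en-1-yl (2R)-2-methylbutanoate F5. Oxidative demethylation with ceric ammonium nitrate (MeCN/H2O, 0 °C) would then rejoin the route at quinone 19, which dithionite reduces to 20 as in step 10.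

Step 3 (ketone synthesis). Proton transfer from the doubly activated α-CH2 of amide 2 to the basic furyllithium may outrun addition, lithium may migrate to the furan α-position on warming, or the β,γ-enone may slip into conjugation. The fallback replaces acyl substitution by carbonyl addition and oxidation, sets out from bromide 4 and returns at ketone 6. Commercial 4-methylpent-3-en-1-ol would be oxidised (Dess–Martin periodinane, NaHCO3, CH2Cl2, 0 °C) to 4-methylpent-3-enal F6 and used at once. Furyllithium 5, generated from 4 as before, would add to it at −78 °C to give racemic 1-[5-(1,3-dioxolan-2-yl)furan-3-yl]-4-methylpent-3-en-1-ol F7. A second buffered Dess–Martin oxidation should give 6.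

Step 4 (asymmetric reduction). Facial discrimination between the 3-furyl group and the CH2-prenyl chain may be insufficient, or hydroboration of the alkene may compete. The fallback sets the stereocentre by C–C bond formation, sets out from bromide 4 and returns at alcohol 7. Furyllithium 5 would be formylated with DMF to 5-(1,3-dioxolan-2-yl)furan-3-carbaldehyde F8. Brown allylation with B-allyldiisopinocampheylborane of the (−)-α-pinene series (Et2O, −78 °C; NaOH, H2O2) should give (1R)-1-[5-(1,3-dioxolan-2-yl)furan-3-yl]but-3-en-1-ol F9. Cross-metathesis with 2-methyl-2-butene (second-generation Grubbs catalyst, CH2Cl2, 40 °C) would convert the allyl terminus into the prenyl group of 7.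

Further compounds
F1 | step 9 | 4-bromo-2-(2,5-dimethoxyphenyl)furan | COc1ccc(OC)c(-c2cc(Br)co2)c1
F2 | step 9 | [5-(2,5-dimethoxyphenyl)furan-3-yl]lithium | [Li]c1coc(-c2cc(OC)ccc2OC)c1
F3 | step 9 | 1-[5-(2,5-dimethoxyphenyl)furan-3-yl]-4-methylpent-3-en-1-one | CC(C)=CCC(=O)c1coc(-c2cc(OC)ccc2OC)c1
F4 | step 9 | (1R)-1-[5-(2,5-dimethoxyphenyl)furan-3-yl]-4-methylpent-3-en-1-ol | O[C@H](CC=C(C)C)c1coc(-c2cc(OC)ccc2OC)c1
F5 | step 9 | (1R)-1-[5-(2,5-dimethoxyphenyl)furan-3-yl]-4-methylpent-3-en-1-yl (2R)-2-methylbutanoate | CC[C@@H](C)C(=O)O[C@H](CC=C(C)C)c1coc(-c2cc(OC)ccc2OC)c1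
F6 | step 3 | 4-methylpent-3-enal | CC(C)=CCC=O
F7 | step 3 | rac-1-[5-(1,3-dioxolan-2-yl)furan-3-yl]-4-methylpent-3-en-1-ol | OC(CC=C(C)C)c1coc(C2OCCO2)c1
F8 | step 4 | 5-(1,3-dioxolan-2-yl)furan-3-carbaldehyde | O=Cc1coc(C2OCCO2)c1
F9 | step 4 | (1R)-1-[5-(1,3-dioxolan-2-yl)furan-3-yl]but-3-en-1-ol | O[C@H](CC=C)c1coc(C2OCCO2)c1
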